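**Retrosynthetic overview**

- Names used: ring A = methylcyclopentane, ring B = cyclooctene, ring C = cyclohexane, ring D = isopropylcyclopentane; in the C/D hydrindane, C7a = quaternary CO2H carbon, C1 = its CH2 neighbour in ring D, C3 = isopropyl-bearing carbon, C3a = ring-fusion CH.
- Endgame: CO2H and the isopropyl CH are freed together by reductive alkyl–oxygen cleavage of a δ-lactone (carboxyl C–O–CMe2); ring B comes from ring-closing metathesis and hydrogenation; the tertiary carbinol comes from addition of the ring A alkenyllithium (from 27) to ring C ketone 17.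
- Key disconnection: bond C7a–C1, closing ring D by intramolecular alkylation of the lactone enolate, in the same flask as the Diels–Alder reaction that builds ring C on unsaturated lactone 10.
- Enabling feature: on ring D the carboxyl carbon on C7a and the isopropyl carbon on C3 are cis-1,3, so they can be tied as a six-membered lactone (C7a, C=O, O, CMe2, C3, C3a); closing C7a–C1 then gives a bicyclo[3.2.1]octane whose geometry enforces the trans C/D fusion.
- Ring order: temporary lactone, then C, then D (from (R)-α-terpineol); A separately by Cp2Zr-mediated enyne cyclisation (from (R)-β-citronellene); B last.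

Key step: step 7

Remark: 1 and 18 are taken as available in high enantiomeric purity; apart from the iridium catalyst of step 9 they are the only sources of absolute configuration.

**Route**

Step 1
Reactants: 1 (R)-α-terpineol
Product: 3 (R)-5,5-dimethyl-4-(3-oxobutyl)dihydrofuran-2(3H)-one, via hydroxy keto acid 2 (not isolated)
Conditions: RuCl3·xH2O (2 mol %), NaIO4 (4 equiv), EtOAc/MeCN/H2O, 0 → 25 °C
Reagents that add atoms: sodium periodate NaIO4 [Na+].[O-]I(=O)(=O)=O
Why: Oxidative alkene cleavage with catalytic ruthenium tetroxide (RuO4) should turn the trisubstituted ring alkene into a methyl ketone and a carboxylic acid that lactonises onto the tertiary alcohol, while the stereocentre of 1 is α to neither new carbonyl and is carried through unchanged.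

Step 2
Reactants: 3 (R)-5,5-dimethyl-4-(3-oxobutyl)dihydrofuran-2(3H)-one
Product: 4 3-[(R)-2,2-dimethyl-5-oxotetrahydrofuran-3-yl]propanoic acid
Conditions: Br2, NaOH, H2O/1,4-dioxane, 0 °C; then aq HCl to pH 2
Reagents that add atoms: sodium hydroxide NaOH [Na+].[OH-]
Why: Haloform reaction, in which exhaustive bromination of the methyl ketone and C–C cleavage by hydroxide give the carboxylate and acidification re-closes the five-membered lactone, with no stereocentre touched.

Step 3
Reactants: 4 3-[(R)-2,2-dimethyl-5-oxotetrahydrofuran-3-yl]propanoic acid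
Product: 6 (R)-5-(2-hydroxyethyl)-6,6-dimethyltetrahydro-2H-pyran-2-one, via dihydroxy acid 5 (not isolated)
Conditions: LiOH (1.0 equiv), THF; LiBH4 (2 equiv), 0 → 25 °C; then 1 M HCl, 25 °C
Reagents that add atoms: none
Why: Chemoselective hydride reduction, in which LiBH4 should reduce the γ-lactone but not the lithium carboxylate, after which the freed tertiary alcohol closes the six-membered lactone on acidification (Thorpe–Ingold assistance) in preference to the seven-membered ring through the primary alcohol.

Step 4
Reactants: 6 (R)-5-(2-hydroxyethyl)-6,6-dimethyltetrahydro-2H-pyran-2-one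
Product: 7 (R)-5-[2-(tert-butyldimethylsilyloxy)ethyl]-6,6-dimethyltetrahydro-2H-pyran-2-one
Conditions: TBSCl, imidazole, CH2Cl2, 25 °C
Reagents that add atoms: tert-butyldimethylsilyl chloride CC(C)(C)[Si](C)(C)Cl
Why: Standard silylation of the primary alcohol so that the next step can use a strong base.

Step 5
Reactants: 7 (R)-5-[2-(tert-butyldimethylsilyloxy)ethyl]-6,6-dimethyltetrahydro-2H-pyran-2-one
Product: 9 (S)-5-[2-(tert-butyldimethylsilyloxy)ethyl]-6,6-dimethyl-5,6-dihydro-2H-pyran-2-one, via α-phenylselanyl lactone 8 (not isolated)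
Conditions: LiN(iPr)2, THF, −78 °C; PhSeBr; then H2O2 (30 %), pyridine, CH2Cl2, 0 → 25 °C
Reagents that add atoms: none
Why: α-Selenenylation of the lactone enolate and selenoxide syn-elimination should give the endocyclic α,β-unsaturated lactone, the only alkene possible because both β-hydrogens sit on the ring CH2.

Step 6
Reactants: 9 (S)-5-[2-(tert-butyldimethylsilyloxy)ethyl]-6,6-dimethyl-5,6-dihydro-2H-pyran-2-one
Product: 10 (S)-5-(2-bromoethyl)-6,6-dimethyl-5,6-dihydro-2H-pyran-2-one
Conditions: Ph3PBr2, CH2Cl2, 0 → 25 °C
Reagents that add atoms: dibromotriphenylphosphorane BrP(Br)(c1ccccc1)(c1ccccc1)c1ccccc1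
Why: Appel-type direct conversion of a primary silyl ether into the bromide (silyl transfer to bromide, then SN2 displacement of the oxyphosphonium), which installs the leaving group without touching the enoate.

Step 7
Reactants: 10 (S)-5-(2-bromoethyl)-6,6-dimethyl-5,6-dihydro-2H-pyran-2-one; 11 2-(trimethylsilyloxy)buta-1,3-diene
Product: 14 trans-fused 3-(2-hydroxypropan-2-yl)-5-(trimethylsilyloxy)-2,3,3a,4,7,7a-hexahydro-1H-indene-7a-carboxylic acid δ-lactone, via Diels–Alder adduct 12 (not isolated), via potassium enolate 13 (not isolated)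
Conditions: 11 (3 equiv), BHT (cat.), toluene, 160 °C, sealed tube; cool; then KN(SiMe3)2 (1.3 equiv), THF, −78 → 0 °C; non-aqueous work-up
Reagents that add atoms: none
Why: A thermal Diels–Alder reaction of the 2-siloxydiene with the unsaturated lactone (closest precedent: siloxydiene cycloadditions to butenolides and dihydropyranones) closes ring C by a suprafacial [4+2] addition in which the nucleophilic CH2 terminus next to the siloxy carbon bonds to the lactone β-carbon, so the masked ketone ends para to the lactone α-carbon. The diene can approach 10 only on the face opposite the 2-bromoethyl chain and the axial methyl of the CMe2 group, which sets the ring-fusion CH (C3a) trans to that chain. KN(SiMe3)2 then removes the only acidic proton, the lactone α-H at the ring fusion (the ketone stays masked as its silyl enol ether, so no ketone enolate can compete), and the planar enolate carbon C7a displaces bromide in a 5-exo-tet intramolecular alkylation, the classical entry to bicyclo[3.2.1]octanes, which closes ring D. Because the two-carbon chain hangs from the lactone carbon next to the CMe2–O carbon, it can reach C7a only from its own face, so the quaternary centre is fixed with the carboxyl cis to the CMe2 carbon and, given the anti cycloaddition, trans to the C3a hydrogen; the trans-hydrindane follows from geometry and not from a selectivity. The selectivities still needed are para regiochemistry and anti facial approach in the cycloaddition, and C-alkylation over O-alkylation and over E2 loss of HBr in the second stage; the first two follow from diene polarity and from the substituents flanking the β-carbon, the last from the five-membered transition state (O-alkylation would need a seven-membered ring). In one flask three C–C bonds, rings C and D and both stereocentres of the C/D fusion should arise from a monocyclic lactone.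

Step 8
Reactants: 15 (E)-but-2-en-1-ol
Product: 16 (E)-but-2-en-1-yl methyl carbonate
Conditions: ClCO2Me, pyridine, CH2Cl2, 0 °C
Reagents that add atoms: methyl chloroformate COC(=O)Cl
Why: Acylation of the allylic alcohol with a chloroformate gives the carbonate leaving group needed for iridium allyl chemistry.

Step 9
Reactants: 14 tricyclic lactone silyl enol ether; 16 (E)-but-2-en-1-yl methyl carbonate
Product: 17 trans-fused 6-[(S)-but-3-en-2-yl]-3-(2-hydroxypropan-2-yl)-5-oxo-octahydro-1H-indene-7a-carboxylic acid δ-lactone (butenyl group equatorial)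
Conditions: [Ir(cod)Cl]2 (2 mol %), O,O'-(1,1'-binaphthalene-2,2'-diyl) N,N-bis(1-phenylethyl)phosphoramidite (4 mol %, enantiomer chosen for the S allylic centre), CsF (0.4 equiv), ZnF2 (1.5 equiv), DME, 50 °C; then DBU, CH2Cl2, 25 °C
Reagents that add atoms: none
Why: Iridium-catalysed branched-selective allylic alkylation (Tsuji–Trost type) of the enolate released from the regiodefined silyl enol ether should attach the substituted allyl terminus to the ring α-carbon, the methyl-bearing stereocentre being set by the chiral phosphoramidite–iridium allyl complex and the ring α-centre being equilibrated by DBU to the equatorial epimer.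

Step 10
Reactants: 18 (R)-3,7-dimethylocta-1,6-diene ((R)-β-citronellene)
Product: 20 (R)-4-methylhex-5-enal, via trisubstituted epoxide 19 (not isolated)
Conditions: mCPBA, CH2Cl2, 0 °C; then H5IO6, THF/H2O, 0 → 25 °C
Reagents that add atoms: 3-chloroperoxybenzoic acid OOC(=O)c1cccc(Cl)c1
Why: Chemoselective Prilezhaev epoxidation of the electron-rich trisubstituted alkene followed by periodic acid cleavage of the epoxide through its diol removes the isopropylidene end as acetone and leaves the remote methyl stereocentre unchanged.

Step 11
Reactants: 20 (R)-4-methylhex-5-enal; 21 (Z)-1,4-bis(benzyloxy)but-2-ene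
Product: 22 (R,E)-7-(benzyloxy)-4-methylhept-5-enal
Conditions: second-generation Hoveyda–Grubbs catalyst (3 mol %), 21 (3 equiv), CH2Cl2, 40 °C
Reagents that add atoms: none
Why: Olefin cross-metathesis of the terminal alkene with an excess of the symmetrical allylic ether should install the benzyloxymethyl group as the favoured E-alkene, the aldehyde being tolerated and no second alkene being present for ring closure.

Step 12
Reactants: 22 (R,E)-7-(benzyloxy)-4-methylhept-5-enal
Product: 23 benzyl (R,E)-8,8-dibromo-4-methylocta-2,7-dien-1-yl ether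
Conditions: CBr4, PPh3, CH2Cl2, 0 °C
Reagents that add atoms: tetrabromomethane BrC(Br)(Br)Br
Why: First stage of the Corey–Fuchs homologation, a Wittig-type dibromo-olefination of the aldehyde with Ph3P=CBr2.

Step 13
Reactants: 23 benzyl (R,E)-8,8-dibromo-4-methylocta-2,7-dien-1-yl ether
Product: 25 benzyl (R,E)-4-methylnon-2-en-7-yn-1-yl ether, via lithium acetylide 24 (not isolated)
Conditions: n-BuLi (2.2 equiv), THF, −78 °C; then MeI, −78 → 25 °C
Reagents that add atoms: iodomethane IC
Why: Second stage of the Corey–Fuchs sequence, in which Br–Li exchange, Fritsch–Buttenberg–Wiechell rearrangement to the lithium acetylide and C-methylation give the methyl alkyne.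

Step 14
Reactants: 25 benzyl (R,E)-4-methylnon-2-en-7-yn-1-yl ether
Product: 27 (2S,3R,Z)-1-(1-iodoethylidene)-3-methyl-2-vinylcyclopentane, via alkenylzirconium benzyloxide 26 (not isolated)
Conditions: Cp2ZrCl2, n-BuLi (2 equiv), THF, −78 °C; add 25, −78 → 25 °C; then I2, −78 → 0 °C
Reagents that add atoms: iodine [I][I]
Why: Cp2Zr-mediated reductive enyne cyclisation, in which oxidative cyclisation closes ring A, β-benzyloxide elimination from the zirconacycle leaves the vinyl group and iodinolysis of the alkenyl–Zr bond gives the tetrasubstituted iodide with iodine cis to the vinyl-bearing carbon (syn-carbometalation), the new ring stereocentre being set trans to the methyl group because the methyl takes the exo position in the bicyclic zirconacycle.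

Step 15
Reactants: 27 (2S,3R,Z)-1-(1-iodoethylidene)-3-methyl-2-vinylcyclopentane; 17 keto lactone
Product: 29 tertiary alcohol from addition of the ring A alkenyl group to the ketone of 17 (hydroxyl axial, cis to the butenyl chain; lactone intact), via alkenyllithium 28 (not isolated)
Conditions: 27, t-BuLi (2.1 equiv), Et2O, −78 °C; then 17, THF, −78 → −40 °C; aq NH4Cl
Reagents that add atoms: none
Why: Iodine–lithium exchange with retention of alkene geometry and 1,2-addition, in which the bulky alkenyllithium should attack the cyclohexanone equatorially to give the axial tertiary alcohol, while the lactone carbonyl (quaternary α-carbon, tertiary alkoxy group) is too hindered to react at −78 °C.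

Step 16
Reactants: 29 tertiary alcohol with two vinyl groups
Product: 30 tetracyclic cyclooctadiene lactone (new cis-CH=CH in ring B)
Conditions: second-generation Grubbs catalyst (10 mol %), toluene, 80 °C
Reagents that add atoms: none
Why: Ring-closing metathesis of the two vinyl groups should close the eight-membered ring B as the cis-cyclooctene, helped by the trans-diequatorial placement of the two arms on ring C and their cis relation across the tetrasubstituted alkene.

Step 17
Reactants: 30 tetracyclic cyclooctadiene lactone
Product: 31 tetracyclic lactone with the tetrasubstituted alkene only (lactone-bridged form of the target)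
Conditions: H2 (1 atm), RhCl(PPh3)3 (10 mol %), benzene/EtOH, 25 °C
Reagents that add atoms: none
Why: Chemoselective homogeneous hydrogenation, in which RhCl(PPh3)3 should reduce the cis-disubstituted ring alkene and leave the tetrasubstituted alkene untouched, with no stereocentre formed.

Step 18
Reactants: 31 tetracyclic lactone
Product: 32 sesterfisheric acid
Conditions: K, 18-crown-6, t-BuNH2/THF, 25 °C; then aq HCl to pH 3
Reagents that add atoms: none
Why: Dissolving-metal alkyl–oxygen fission of a hindered tertiary-alkyl ester (the known deoxygenation of tertiary alcohols through their esters), in which the lactone radical anion should fragment to the carboxylate and a tertiary radical that is reduced and protonated to the isopropyl group, so one step frees both the acid and the isopropyl group while the ring carbon bearing it keeps its configuration and the carbinol is protected as its alkoxide.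

**Compound list**

1 | (R)-α-terpineol, 2-[(1R)-4-methylcyclohex-3-en-1-yl]propan-2-ol | CC1=CC[C@H](C(C)(C)O)CC1 | starting material
2 | (R)-3-(2-hydroxypropan-2-yl)-6-oxoheptanoic acid | CC(=O)CC[C@H](CC(=O)O)C(C)(C)O | intermediate
3 | (R)-5,5-dimethyl-4-(3-oxobutyl)dihydrofuran-2(3H)-one | CC(=O)CC[C@@H]1CC(=O)OC1(C)C | intermediate
4 | 3-[(R)-2,2-dimethyl-5-oxotetrahydrofuran-3-yl]propanoic acid | OC(=O)CC[C@@H]1CC(=O)OC1(C)C | intermediate
5 | (R)-5-hydroxy-4-(2-hydroxyethyl)-5-methylhexanoic acid | OCC[C@@H](CCC(=O)O)C(C)(C)O | intermediate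
6 | (R)-5-(2-hydroxyethyl)-6,6-dimethyltetrahydro-2H-pyran-2-one | OCC[C@H]1CCC(=O)OC1(C)C | intermediate
7 | (R)-5-[2-(tert-butyldimethylsilyloxy)ethyl]-6,6-dimethyltetrahydro-2H-pyran-2-one | CC(C)(C)[Si](C)(C)OCC[C@H]1CCC(=O)OC1(C)C | intermediate
8 | (5S)-5-[2-(tert-butyldimethylsilyloxy)ethyl]-6,6-dimethyl-3-(phenylselanyl)tetrahydro-2H-pyran-2-one (both C3 epimers) | CC(C)(C)[Si](C)(C)OCC[C@H]1CC([Se]c2ccccc2)C(=O)OC1(C)C | intermediate
9 | (S)-5-[2-(tert-butyldimethylsilyloxy)ethyl]-6,6-dimethyl-5,6-dihydro-2H-pyran-2-one | CC(C)(C)[Si](C)(C)OCC[C@H]1C=CC(=O)OC1(C)C | intermediate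
10 | (S)-5-(2-bromoethyl)-6,6-dimethyl-5,6-dihydro-2H-pyran-2-one | BrCC[C@H]1C=CC(=O)OC1(C)C | intermediate
11 | 2-(trimethylsilyloxy)buta-1,3-diene | C=CC(=C)O[Si](C)(C)C | starting material
12 | cis-fused 4-(2-bromoethyl)-3,3-dimethyl-6-(trimethylsilyloxy)-3,4,4a,5,8,8a-hexahydro-1H-isochromen-1-one (4a-H and 8a-H cis, 4-H trans to 4a-H) | BrCC[C@H]1[C@@H]2CC(O[Si](C)(C)C)=CC[C@@H]2C(=O)OC1(C)C | intermediate
13 | potassium lactone enolate of 12 | BrCC[C@H]1[C@@H]2CC(O[Si](C)(C)C)=CCC2=C([O-])OC1(C)C.[K+] | intermediate
14 | trans-fused 3-(2-hydroxypropan-2-yl)-5-(trimethylsilyloxy)-2,3,3a,4,7,7a-hexahydro-1H-indene-7a-carboxylic acid δ-lactone (3a-H trans to the 7a-carboxyl, lactone bridge on the carboxyl face) | C[Si](C)(C)OC1=CC[C@@]2(C(=O)O3)CC[C@H](C3(C)C)[C@@H]2C1 | intermediate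
15 | (E)-but-2-en-1-ol | C/C=C/CO | starting material
16 | (E)-but-2-en-1-yl methyl carbonate | C/C=C/COC(=O)OC | intermediate
17 | trans-fused 6-[(S)-but-3-en-2-yl]-3-(2-hydroxypropan-2-yl)-5-oxo-octahydro-1H-indene-7a-carboxylic acid δ-lactone (6-substituent equatorial, 6-H cis to the 7a-carboxyl) | C=C[C@H](C)[C@H]1C[C@@]2(C(=O)O3)CC[C@H](C3(C)C)[C@@H]2CC1=O | intermediate
18 | (R)-3,7-dimethylocta-1,6-diene ((R)-β-citronellene) | CC(C)=CCC[C@@H](C)C=C | starting material
19 | 2,2-dimethyl-3-[(R)-3-methylpent-4-en-1-yl]oxirane (both epoxide epimers) | CC1(C)OC1CC[C@@H](C)C=C | intermediate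
20 | (R)-4-methylhex-5-enal | O=CCC[C@@H](C)C=C | intermediate
21 | (Z)-1,4-bis(benzyloxy)but-2-ene | c1ccccc1COC/C=C\COCc1ccccc1 | starting material
22 | (R,E)-7-(benzyloxy)-4-methylhept-5-enal | O=CCC[C@@H](C)/C=C/COCc1ccccc1 | intermediate
23 | benzyl (R,E)-8,8-dibromo-4-methylocta-2,7-dien-1-yl ether | BrC(Br)=CCC[C@@H](C)/C=C/COCc1ccccc1 | intermediate
24 | lithium acetylide of benzyl (R,E)-4-methyloct-2-en-7-yn-1-yl ether | [Li]C#CCC[C@@H](C)/C=C/COCc1ccccc1 | intermediate
25 | benzyl (R,E)-4-methylnon-2-en-7-yn-1-yl ether | CC#CCC[C@@H](C)/C=C/COCc1ccccc1 | intermediate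
26 | (Z)-{1-[(2S,3R)-3-methyl-2-vinylcyclopentylidene]ethyl}bis(cyclopentadienyl)zirconium benzyloxide | [Zr](C1C=CC=C1)(C1C=CC=C1)(OCc1ccccc1)/C(C)=C1/CC[C@@H](C)[C@@H]1C=C | intermediate
27 | (2S,3R,Z)-1-(1-iodoethylidene)-3-methyl-2-vinylcyclopentane | I/C(C)=C1/CC[C@@H](C)[C@@H]1C=C | intermediate
28 | alkenyllithium from 27 (lithium in place of iodine, geometry retained) | [Li]/C(C)=C1/CC[C@@H](C)[C@@H]1C=C | intermediate
29 | tertiary alcohol: 17 with its ketone carbon bearing axial OH and the 1-[(2S,3R)-3-methyl-2-vinylcyclopentylidene]ethyl group (carbinol carbon cis to the vinyl-bearing ring carbon across the alkene) | C=C[C@H](C)[C@H]1C[C@@]2(C(=O)O3)CC[C@H](C3(C)C)[C@@H]2C[C@]1(O)/C(C)=C1/CC[C@@H](C)[C@@H]1C=C | intermediate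
30 | tetracyclic 5-8-6-5 lactone with the tetrasubstituted alkene and a cis-disubstituted alkene in ring B | C/C1=C2\CC[C@@H](C)[C@@H]2/C=C\[C@H](C)[C@H]2C[C@@]3(C(=O)O4)CC[C@H](C4(C)C)[C@@H]3C[C@]12O | intermediate
31 | sesterfisheric acid with its carboxyl esterified by the tertiary carbon that becomes the isopropyl CH (bridged δ-lactone) | C/C1=C2\CC[C@@H](C)[C@@H]2CC[C@H](C)[C@H]2C[C@@]3(C(=O)O4)CC[C@H](C4(C)C)[C@@H]3C[C@]12O | intermediate
32 | sesterfisheric acid | C/C1=C2\CC[C@@H](C)[C@@H]2CC[C@H](C)[C@H]2C[C@@]3(C(=O)O)CC[C@H](C(C)C)[C@@H]3C[C@]12O | target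

**Step count and risks**

Total step count: 18. Longest linear sequence: 12 steps (steps 1–7, 9, 15–18, from 1).

Steps most likely to fail:

1. Step 7. The thermal cycloaddition to the hindered, unactivated enoate may be outrun by polymerisation of the diene, or para regiocontrol may erode. The fallback sets out from 10 and uses a more reactive diene with a stepwise finish. Cycloaddition of 10 with (E)-1-methoxy-3-(trimethylsilyloxy)buta-1,3-diene (toluene, 110 °C) should give the methoxy silyl enol ether cycloadduct F1. Dilute HCl in THF removes the silyl group and methanol to give the cis-fused bicyclic enone F2. KN(SiMe3)2 (THF, −78 → 0 °C) forms the vinylogous lactone enolate, which closes the same bond by the same 5-exo-tet alkylation to give the tricyclic enone F3. Rhodium-catalysed 1,4-hydrosilylation (Et3SiH, RhCl(PPh3)3) gives the triethylsilyl enol ether F4. F4 is taken through the conditions of step 9 in place of 14, and the route is rejoined at 17.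

2. Step 9. Catalyst and substrate control may be mismatched at the new methyl-bearing carbon, attack may occur at the unsubstituted allyl terminus, or turnover may be slow with the hindered enolate. The fallback sets out from 14 and builds the side chain by aldol condensation and conjugate addition. A Mukaiyama aldol reaction with acetaldehyde (BF3·OEt2, CH2Cl2, −78 °C) should give the β-hydroxy ketone F5. Acid-catalysed dehydration (TsOH, benzene, 80 °C) gives the (E)-ethylidene ketone F6. Rhodium-catalysed asymmetric conjugate addition of a vinyl group (potassium vinyltrifluoroborate, [Rh(cod)OH]2, (S)- or (R)-BINAP, dioxane/H2O) sets the methyl-bearing carbon under catalyst control. DBU equilibration of the ring α-centre then gives 17.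

3. Step 18. Electron transfer may take the acyl–oxygen path (over-reduction to a diol) or also cleave the C–O bond of the allylic carbinol. The fallback sets out from 31 and replaces the one-step fission by a radical deoxygenation. KOSiMe3 (THF, 60 °C) opens the lactone and MeI methylates the carboxylate in the same flask to give the dihydroxy methyl ester F7. Methyl chlorooxoacetate (pyridine, DMAP) should acylate only the acyclic dimethylcarbinol, the ring carbinol being too hindered, to give the methyl oxalate F8. Bu3SnH and AIBN (toluene, 110 °C) remove the oxalate by the tertiary radical to give the isopropyl methyl ester F9. SN2 demethylation with LiSPr in HMPA then gives 32.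

Further compounds
F1 | step 7 | cis-fused 4-(2-bromoethyl)-8-methoxy-3,3-dimethyl-6-(trimethylsilyloxy)-3,4,4a,5,8,8a-hexahydro-1H-isochromen-1-one (both C8 epimers) | BrCC[C@H]1[C@@H]2CC(O[Si](C)(C)C)=CC(OC)[C@@H]2C(=O)OC1(C)C
F2 | step 7 | cis-fused 4-(2-bromoethyl)-3,3-dimethyl-4,4a,5,8a-tetrahydro-1H-isochromene-1,6(3H)-dione | BrCC[C@H]1[C@@H]2CC(=O)C=C[C@@H]2C(=O)OC1(C)C
F3 | step 7 | trans-fused 3-(2-hydroxypropan-2-yl)-5-oxo-2,3,3a,4,5,7a-hexahydro-1H-indene-7a-carboxylic acid δ-lactone | O=C1C=C[C@@]2(C(=O)O3)CC[C@H](C3(C)C)[C@@H]2C1
F4 | step 7 | triethylsilyl analogue of 14 | CC[Si](CC)(CC)OC1=CC[C@@]2(C(=O)O3)CC[C@H](C3(C)C)[C@@H]2C1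
F5 | step 9 | 6-(1-hydroxyethyl) analogue of 17 (epimers at the carbinol and at C6) | CC(O)C1C[C@@]2(C(=O)O3)CC[C@H](C3(C)C)[C@@H]2CC1=O
F6 | step 9 | (E)-6-ethylidene analogue of 17 | C/C=C1\C[C@@]2(C(=O)O3)CC[C@H](C3(C)C)[C@@H]2CC1=O
F7 | step 18 | methyl ester of the seco acid of 31 with free 2-hydroxypropan-2-yl group | C/C1=C2\CC[C@@H](C)[C@@H]2CC[C@H](C)[C@H]2C[C@@]3(C(=O)OC)CC[C@H](C(C)(C)O)[C@@H]3C[C@]12O
F8 | step 18 | methyl oxalate of the dimethylcarbinol of F7 | C/C1=C2\CC[C@@H](C)[C@@H]2CC[C@H](C)[C@H]2C[C@@]3(C(=O)OC)CC[C@H](C(C)(C)OC(=O)C(=O)OC)[C@@H]3C[C@]12O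
F9 | step 18 | sesterfisheric acid methyl ester | C/C1=C2\CC[C@@H](C)[C@@H]2CC[C@H](C)[C@H]2C[C@@]3(C(=O)OC)CC[C@H](C(C)C)[C@@H]3C[C@]12O
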